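**Retrosynthetic overview**

1. C2–C3 is cut first (acetate silyl ketene acetal plus a C3 peroxycarbenium ion). C9=C10 is cut next (Julia–Kocienski). This leads back to a 3‑methoxy‑1,2‑dioxane aldehyde (C3–C9) and a C10–C14 phenyltetrazolyl sulfone.
2. The 1,2‑dioxane (O1–O2–C3–C4–C5–C6) is opened at both C–O bonds. In the forward direction H2O2 is stitched between the C3 aldehyde and the C5=C6 alkene of an acyclic enal by perhydrolysis and then 6‑endo iodoperoxidation. The auxiliary C5 iodide and C3 methoxy group are removed later.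
3. Enabling feature: ring carbons C3 and C6 both carry oxygen, are 1,4‑related and flank the C4 methyl stereocentre. The ring chair has C4–Me equatorial, C6–Me axial, C6–CH2 equatorial and C3–CH2 axial. An (E)‑C5=C6 alkene allylic to C4 therefore relays C4 to C6 (A(1,3) strain, anti addition), and the C3 cation relays C4/C6 to C3 (axial attack).
4. The enal comes from a Negishi coupling of a Roche‑ester‑derived vinyl iodide (C3–C6) with a zinc reagent from (S)‑3‑bromo‑2‑methylpropanol (C7–C9). The sulfone comes from an organocatalytic conjugate vinylation of crotonaldehyde, which sets C12.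
5. Ring order: the phenyl ring is bought. The 1,2‑dioxane is the only ring made, and so the last one closed.

Key step: step 10

Remark on numbering: C1 is the carboxyl carbon and C14 the benzylic alkene carbon; O2 sits on C3 and O1 on C6.
Remark on C3: in the methoxy hydroperoxide and in all 3‑methoxy‑1,2‑dioxanes C3 is an epimer mixture without consequence, because it is planarised in step 18. It is therefore left undefined in their SMILES.
Assumption: both enantiomers of the imidazolidinone catalyst and all numbered starting materials are taken as commercial.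

**Step 1**
Reactants: 1 methyl (R)-3-hydroxy-2-methylpropanoate (Roche ester)
Product: 2 methyl (R)-3-(tert-butyldimethylsilyloxy)-2-methylpropanoate
Conditions: TBSCl, imidazole, CH2Cl2, 0 °C to rt
Reagents that add atoms: tert-butyldimethylsilyl chloride CC(C)(C)[Si](C)(C)Cl
Why: Standard silylation of a primary alcohol; the stereocentre bought with 1 (the future C4) is not touched.

**Step 2**
Reactants: 2 methyl (R)-3-(tert-butyldimethylsilyloxy)-2-methylpropanoate
Product: 3 (R)-3-(tert-butyldimethylsilyloxy)-2-methylpropanal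
Conditions: DIBAL-H, CH2Cl2, −78 °C; Rochelle salt work-up
Reagents that add atoms: none
Why: Partial ester reduction with DIBAL-H, in which the tetrahedral aluminium alkoxide survives at −78 °C until work-up, so the aldehyde should form without over-reduction or epimerisation at C4.

**Step 3**
Reactants: 3 (R)-3-(tert-butyldimethylsilyloxy)-2-methylpropanal
Product: 4 (S)-tert-butyl[(4,4-dibromo-2-methylbut-3-en-1-yl)oxy]dimethylsilane
Conditions: CBr4, PPh3, CH2Cl2, 0 °C
Reagents that add atoms: carbon tetrabromide BrC(Br)(Br)Br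
Why: Corey–Fuchs (Ramirez) dibromoolefination, a Wittig-type reaction under essentially neutral conditions that leaves the α-stereocentre and the silyl ether intact.

**Step 4**
Reactants: 4 (S)-tert-butyl[(4,4-dibromo-2-methylbut-3-en-1-yl)oxy]dimethylsilane
Product: 6 (S)-tert-butyldimethyl[(2-methylpent-3-yn-1-yl)oxy]silane, via lithium acetylide 5 (not isolated)
Conditions: n-BuLi (2.2 equiv), THF, −78 °C; then MeI, −78 °C to rt
Reagents that add atoms: iodomethane CI
Why: Second stage of the Corey–Fuchs sequence, in which Br/Li exchange, α-elimination with 1,2-shift and deprotonation give the acetylide, whose SN2 methylation installs the future C6 methyl group.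

**Step 5**
Reactants: 6 (S)-tert-butyldimethyl[(2-methylpent-3-yn-1-yl)oxy]silane
Product: 8 (S,E)-tert-butyl[(4-iodo-2-methylpent-3-en-1-yl)oxy]dimethylsilane, via alkenylzirconocene chloride 7 (not isolated)
Conditions: Cp2Zr(H)Cl (excess), THF, 40 °C; then I2, −20 °C
Reagents that add atoms: iodine II
Why: Hydrozirconation–iodinolysis, in which syn addition places Zr on the less hindered alkyne carbon next to the methyl group (excess reagent equilibrates the regioisomers) and iodine replaces Zr with retention, fixing the (E)-alkene with C6–Me cis to C4.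

**Step 6**
Reactants: 9 (S)-3-bromo-2-methylpropan-1-ol
Product: 10 (S)-(3-bromo-2-methylpropoxy)(tert-butyl)diphenylsilane
Conditions: TBDPSCl, imidazole, CH2Cl2, rt
Reagents that add atoms: tert-butyldiphenylsilyl chloride CC(C)(C)[Si](Cl)(c1ccccc1)c1ccccc1
Why: Standard silylation; the stereocentre bought with 9 (the future C8) is not touched, and the bulky silyl ether oxygen will be non-nucleophilic in step 10.

**Step 7**
Reactants: 10 (S)-(3-bromo-2-methylpropoxy)(tert-butyl)diphenylsilane; 8 (S,E)-tert-butyl[(4-iodo-2-methylpent-3-en-1-yl)oxy]dimethylsilane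
Product: 12 (2S,3E,6R)-1-(tert-butyldimethylsilyloxy)-7-(tert-butyldiphenylsilyloxy)-2,4,6-trimethylhept-3-ene, via alkylzinc bromide 11 (not isolated)
Conditions: Zn dust, LiCl, THF, 50 °C; then 8, Pd(dppf)Cl2 (5 mol %), THF, rt to 40 °C
Reagents that add atoms: none
Why: LiCl-promoted zinc insertion followed by Negishi sp3–sp2 cross-coupling, which forms C6–C7 with retention of the alkene geometry and touches neither C4 nor C8.

**Step 8**
Reactants: 12 (2S,3E,6R)-1-(tert-butyldimethylsilyloxy)-7-(tert-butyldiphenylsilyloxy)-2,4,6-trimethylhept-3-ene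
Product: 13 (2S,3E,6R)-7-(tert-butyldiphenylsilyloxy)-2,4,6-trimethylhept-3-en-1-ol
Conditions: CSA (10 mol %), MeOH/CH2Cl2, 0 °C
Reagents that add atoms: none
Why: Acid-catalysed methanolysis distinguishes the labile primary TBS ether from the much more robust TBDPS ether.

**Step 9**
Reactants: 13 (2S,3E,6R)-7-(tert-butyldiphenylsilyloxy)-2,4,6-trimethylhept-3-en-1-ol
Product: 14 (2S,3E,6R)-7-(tert-butyldiphenylsilyloxy)-2,4,6-trimethylhept-3-enal
Conditions: Dess–Martin periodinane, NaHCO3, CH2Cl2, 0 °C; used at once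
Reagents that add atoms: none
Why: Buffered Dess–Martin oxidation is mild enough to give the α-chiral β,γ-unsaturated aldehyde without epimerisation at C4 or migration of the alkene into conjugation.

**Step 10**
Reactants: 14 (2S,3E,6R)-7-(tert-butyldiphenylsilyloxy)-2,4,6-trimethylhept-3-enal
Product: 16 (4R,5S,6R)-6-[(R)-3-(tert-butyldiphenylsilyloxy)-2-methylpropyl]-5-iodo-3-methoxy-4,6-dimethyl-1,2-dioxane (C3 anomers), via methoxy hydroperoxide 15 (not isolated)
Conditions: urea·H2O2, Sc(OTf)3 (10 mol %), MeOH, 0 °C; aqueous wash and solvent switch; NIS (1.1 equiv), CH2Cl2, 0 °C, dark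
Reagents that add atoms: urea–hydrogen peroxide OO.NC(N)=O; methanol CO; N-iodosuccinimide O=C1CCC(=O)N1I
Why: Sc(III)-catalysed perhydrolysis in methanol turns the C3 aldehyde into the α-methoxy hydroperoxide 15, and NIS then forms a reversible iodonium ion on the only alkene (C5=C6), which the terminal peroxide oxygen opens at tertiary C6, so that H2O2 ends up stitched between C3 and C6 and both ring C–O bonds are made in one operation. The closest known reaction types are the perhydrolysis of carbonyl compounds to alkoxy hydroperoxides and the cycloperoxyiodination (halocyclisation) of unsaturated hydroperoxides and hydroperoxy acetals. The 1,2-dioxane closes in the 6-endo-trig mode by anti addition of iodine and oxygen across the alkene. C6 is controlled by C4 through A(1,3) strain: because C6–Me is cis to C4 in the (E)-alkene, only the rotamer with C4–H in the alkene plane is populated and the peroxide tether reaches one face, giving the chair with C4–Me and the C7 chain equatorial and C6–Me axial, whereas the other face would need a syn-diaxial C4–Me/C6–Me pair, and it is the alkene geometry that decides which of Me and CH2 becomes axial. C5 (equatorial iodide, anti to O1) follows from the anti addition and is erased in step 11, and C3 forms as an anomer mixture that is erased in step 18. The step needs 6-endo over 5-exo closure, which the Markovnikov bias of the trisubstituted iodonium ion secures (tertiary C6 against the hindered secondary C5), and chemoselectivity, which is secured because the side-chain alkenes are not yet present and the TBDPS ether oxygen is not nucleophilic.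

**Step 11**
Reactants: 16 (4R,5S,6R)-6-[(R)-3-(tert-butyldiphenylsilyloxy)-2-methylpropyl]-5-iodo-3-methoxy-4,6-dimethyl-1,2-dioxane
Product: 17 (4S,6R)-6-[(R)-3-(tert-butyldiphenylsilyloxy)-2-methylpropyl]-3-methoxy-4,6-dimethyl-1,2-dioxane
Conditions: Bu3SnH (1.5 equiv, 0.5 M), Et3B (cat.)/air, toluene, 0 °C
Reagents that add atoms: none
Why: Radical-chain deiodination with tin hydride, in which iodine abstraction is far faster than stannyl attack on O–O, the endocyclic O–O bond is misaligned for attack by the C5 radical, and concentrated stannane traps that radical quickly, removing the auxiliary C5 stereocentre.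

**Step 12**
Reactants: 17 (4S,6R)-6-[(R)-3-(tert-butyldiphenylsilyloxy)-2-methylpropyl]-3-methoxy-4,6-dimethyl-1,2-dioxane
Product: 18 (R)-3-[(4S,6R)-3-methoxy-4,6-dimethyl-1,2-dioxan-6-yl]-2-methylpropan-1-ol
Conditions: TBAF, AcOH, THF, 0 °C to rt
Reagents that add atoms: none
Why: Buffered fluoride desilylation is neither reducing nor strongly basic, so the dialkyl peroxide and the peroxyacetal C3–H should survive.

**Step 13**
Reactants: 18 (R)-3-[(4S,6R)-3-methoxy-4,6-dimethyl-1,2-dioxan-6-yl]-2-methylpropan-1-ol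
Product: 19 (R)-3-[(4S,6R)-3-methoxy-4,6-dimethyl-1,2-dioxan-6-yl]-2-methylpropanal
Conditions: Dess–Martin periodinane, NaHCO3, CH2Cl2, 0 °C to rt
Reagents that add atoms: none
Why: Dess–Martin oxidation is compatible with peroxides and does not epimerise the α-stereocentre C8.

**Step 14**
Reactants: 20 (E)-crotonaldehyde; 21 potassium (E)-styryltrifluoroborate
Product: 23 (S,E)-3-methyl-5-phenylpent-4-en-1-ol, via aldehyde 22 (not isolated)
Conditions: (2R,5R)-5-benzyl-2-tert-butyl-3-methylimidazolidin-4-one·HCl (20 mol %), HF (aq., 1 equiv), DME, −20 °C; then NaBH4, EtOH, 0 °C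
Reagents that add atoms: none
Why: Iminium-ion organocatalytic conjugate vinylation, in which the benzyl and tert-butyl groups of the catalyst shield one face of the (E)-iminium ion so that the styryl group adds to the open face of the β-carbon and sets C12 as (S) by catalyst control (the (2R,5R) enantiomer is chosen by analogy with the known sense of induction of this catalyst class), and borohydride then reduces the aldehyde in the same flask.

**Step 15**
Reactants: 23 (S,E)-3-methyl-5-phenylpent-4-en-1-ol; 24 1-phenyl-1H-tetrazole-5-thiol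
Product: 25 5-{[(S,E)-3-methyl-5-phenylpent-4-en-1-yl]sulfanyl}-1-phenyl-1H-tetrazole
Conditions: PPh3, DIAD, THF, 0 °C to rt
Reagents that add atoms: none
Why: Mitsunobu thioetherification at a primary carbon; no stereocentre is involved.

**Step 16**
Reactants: 25 5-{[(S,E)-3-methyl-5-phenylpent-4-en-1-yl]sulfanyl}-1-phenyl-1H-tetrazole
Product: 26 5-{[(S,E)-3-methyl-5-phenylpent-4-en-1-yl]sulfonyl}-1-phenyl-1H-tetrazole
Conditions: H2O2 (30 % aq.), (NH4)6Mo7O24·4H2O (10 mol %), EtOH, 0 °C to rt
Reagents that add atoms: hydrogen peroxide OO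
Why: Molybdate-catalysed sulfide-to-sulfone oxidation, which is chemoselective for sulfur over the styrenyl alkene.

**Step 17**
Reactants: 26 5-{[(S,E)-3-methyl-5-phenylpent-4-en-1-yl]sulfonyl}-1-phenyl-1H-tetrazole; 19 (R)-3-[(4S,6R)-3-methoxy-4,6-dimethyl-1,2-dioxan-6-yl]-2-methylpropanal
Product: 28 (4S,6R)-6-[(2R,3E,6S,7E)-2,6-dimethyl-8-phenylocta-3,7-dien-1-yl]-3-methoxy-4,6-dimethyl-1,2-dioxane, via potassiated sulfone 27 (not isolated)
Conditions: KHMDS (1.0 equiv), DME, −78 °C, 30 min; then 19, −78 °C to rt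
Reagents that add atoms: none
Why: Julia–Kocienski olefination, in which the pre-metalated phenyltetrazolyl sulfone adds to the aldehyde faster than it can attack the peroxide or the peroxyacetal C–H (no free base and no carbanion on the dioxane fragment), and Smiles rearrangement with anti elimination should favour the (E)-C9=C10 alkene without epimerising C8.

**Step 18**
Reactants: 28 (4S,6R)-6-[(2R,3E,6S,7E)-2,6-dimethyl-8-phenylocta-3,7-dien-1-yl]-3-methoxy-4,6-dimethyl-1,2-dioxane; 29 tert-butyl[(1-methoxyvinyl)oxy]dimethylsilane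
Product: 31 methyl 2-{(3S,4S,6R)-6-[(2R,3E,6S,7E)-2,6-dimethyl-8-phenylocta-3,7-dien-1-yl]-4,6-dimethyl-1,2-dioxan-3-yl}acetate, via peroxycarbenium triflate 30 (not isolated)
Conditions: 29 (3 equiv), TMSOTf (20 mol %), CH2Cl2, −78 °C
Reagents that add atoms: none
Why: Lewis-acid ionisation of the peroxyacetal and Mukaiyama-type capture of the peroxycarbenium ion by the silyl ketene acetal, in which the half-chair is locked with C4–Me and the C7 chain pseudoequatorial (the flipped form has them syn-diaxial) and is attacked along the axial, chair-like trajectory, placing CH2CO2Me axial at C3, cis to C4–Me and to the C6 chain.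

**Step 19**
Reactants: 31 methyl 2-{(3S,4S,6R)-6-[(2R,3E,6S,7E)-2,6-dimethyl-8-phenylocta-3,7-dien-1-yl]-4,6-dimethyl-1,2-dioxan-3-yl}acetate
Product: 33 2-{(3S,4S,6R)-6-[(2R,3E,6S,7E)-2,6-dimethyl-8-phenylocta-3,7-dien-1-yl]-4,6-dimethyl-1,2-dioxan-3-yl}acetic acid (target), via lithium carboxylate 32 (not isolated)
Conditions: LiOH, THF/H2O, 0 °C to rt; then 1 M HCl to pH 3–4, 0 °C
Reagents that add atoms: lithium hydroxide [Li+].[OH-]
Why: Mild ester saponification, in which hydroxide attacks the unhindered methyl ester faster than it removes the C2 protons, so the β-peroxy ester should not undergo retro-oxa-Michael opening and no stereocentre is touched.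

**Compound list**

1 | methyl (R)-3-hydroxy-2-methylpropanoate | COC(=O)[C@H](C)CO | starting material
2 | methyl (R)-3-(tert-butyldimethylsilyloxy)-2-methylpropanoate | COC(=O)[C@H](C)CO[Si](C)(C)C(C)(C)C | intermediate
3 | (R)-3-(tert-butyldimethylsilyloxy)-2-methylpropanal | O=C[C@H](C)CO[Si](C)(C)C(C)(C)C | intermediate
4 | (S)-tert-butyl[(4,4-dibromo-2-methylbut-3-en-1-yl)oxy]dimethylsilane | BrC(Br)=C[C@H](C)CO[Si](C)(C)C(C)(C)C | intermediate
5 | lithium acetylide of (S)-tert-butyldimethyl[(2-methylbut-3-yn-1-yl)oxy]silane | [Li]C#C[C@H](C)CO[Si](C)(C)C(C)(C)C | intermediate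
6 | (S)-tert-butyldimethyl[(2-methylpent-3-yn-1-yl)oxy]silane | CC#C[C@H](C)CO[Si](C)(C)C(C)(C)C | intermediate
7 | (E)-alkenylzirconocene chloride (Zr on C6, trans to C4) | Cl[Zr](C1C=CC=C1)(C1C=CC=C1)/C(C)=C/[C@H](C)CO[Si](C)(C)C(C)(C)C | intermediate
8 | (S,E)-tert-butyl[(4-iodo-2-methylpent-3-en-1-yl)oxy]dimethylsilane | I/C(C)=C/[C@H](C)CO[Si](C)(C)C(C)(C)C | intermediate
9 | (S)-3-bromo-2-methylpropan-1-ol | OC[C@H](C)CBr | starting material
10 | (S)-(3-bromo-2-methylpropoxy)(tert-butyl)diphenylsilane | CC(C)(C)[Si](c1ccccc1)(c1ccccc1)OC[C@H](C)CBr | intermediate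
11 | (S)-[3-(tert-butyldiphenylsilyloxy)-2-methylpropyl]zinc bromide | CC(C)(C)[Si](c1ccccc1)(c1ccccc1)OC[C@H](C)C[Zn]Br | intermediate
12 | (2S,3E,6R)-1-(tert-butyldimethylsilyloxy)-7-(tert-butyldiphenylsilyloxy)-2,4,6-trimethylhept-3-ene | CC(C)(C)[Si](c1ccccc1)(c1ccccc1)OC[C@H](C)C/C(C)=C/[C@H](C)CO[Si](C)(C)C(C)(C)C | intermediate
13 | (2S,3E,6R)-7-(tert-butyldiphenylsilyloxy)-2,4,6-trimethylhept-3-en-1-ol | CC(C)(C)[Si](c1ccccc1)(c1ccccc1)OC[C@H](C)C/C(C)=C/[C@H](C)CO | intermediate
14 | (2S,3E,6R)-7-(tert-butyldiphenylsilyloxy)-2,4,6-trimethylhept-3-enal | CC(C)(C)[Si](c1ccccc1)(c1ccccc1)OC[C@H](C)C/C(C)=C/[C@H](C)C=O | intermediate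
15 | (2S,3E,6R)-7-(tert-butyldiphenylsilyloxy)-1-methoxy-2,4,6-trimethylhept-3-en-1-yl hydroperoxide (C1 epimers) | CC(C)(C)[Si](c1ccccc1)(c1ccccc1)OC[C@H](C)C/C(C)=C/[C@H](C)C(OC)OO | intermediate
16 | (4R,5S,6R)-6-[(R)-3-(tert-butyldiphenylsilyloxy)-2-methylpropyl]-5-iodo-3-methoxy-4,6-dimethyl-1,2-dioxane (C3 anomers) | CC(C)(C)[Si](c1ccccc1)(c1ccccc1)OC[C@H](C)C[C@]1(C)[C@@H](I)[C@H](C)C(OC)OO1 | intermediate
17 | (4S,6R)-6-[(R)-3-(tert-butyldiphenylsilyloxy)-2-methylpropyl]-3-methoxy-4,6-dimethyl-1,2-dioxane (C3 anomers) | CC(C)(C)[Si](c1ccccc1)(c1ccccc1)OC[C@H](C)C[C@]1(C)C[C@H](C)C(OC)OO1 | intermediate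
18 | (R)-3-[(4S,6R)-3-methoxy-4,6-dimethyl-1,2-dioxan-6-yl]-2-methylpropan-1-ol | OC[C@H](C)C[C@]1(C)C[C@H](C)C(OC)OO1 | intermediate
19 | (R)-3-[(4S,6R)-3-methoxy-4,6-dimethyl-1,2-dioxan-6-yl]-2-methylpropanal | O=C[C@H](C)C[C@]1(C)C[C@H](C)C(OC)OO1 | intermediate
20 | (E)-crotonaldehyde | C/C=C/C=O | starting material
21 | potassium (E)-styryltrifluoroborate | [K+].F[B-](F)(F)/C=C/c1ccccc1 | starting material
22 | (S,E)-3-methyl-5-phenylpent-4-enal | C[C@H](/C=C/c1ccccc1)CC=O | intermediate
23 | (S,E)-3-methyl-5-phenylpent-4-en-1-ol | C[C@H](/C=C/c1ccccc1)CCO | intermediate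
24 | 1-phenyl-1H-tetrazole-5-thiol | Sc1nnnn1-c1ccccc1 | starting material
25 | 5-{[(S,E)-3-methyl-5-phenylpent-4-en-1-yl]sulfanyl}-1-phenyl-1H-tetrazole | C[C@H](/C=C/c1ccccc1)CCSc1nnnn1-c1ccccc1 | intermediate
26 | 5-{[(S,E)-3-methyl-5-phenylpent-4-en-1-yl]sulfonyl}-1-phenyl-1H-tetrazole | C[C@H](/C=C/c1ccccc1)CCS(=O)(=O)c1nnnn1-c1ccccc1 | intermediate
27 | α-potassio derivative of sulfone 26 | C[C@H](/C=C/c1ccccc1)CC([K])S(=O)(=O)c1nnnn1-c1ccccc1 | intermediate
28 | (4S,6R)-6-[(2R,3E,6S,7E)-2,6-dimethyl-8-phenylocta-3,7-dien-1-yl]-3-methoxy-4,6-dimethyl-1,2-dioxane (C3 anomers) | C[C@H](/C=C/c1ccccc1)C/C=C/[C@H](C)C[C@]1(C)C[C@H](C)C(OC)OO1 | intermediate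
29 | tert-butyl[(1-methoxyvinyl)oxy]dimethylsilane | C=C(OC)O[Si](C)(C)C(C)(C)C | starting material
30 | C3 peroxycarbenium triflate derived from 28 | C[C@H](/C=C/c1ccccc1)C/C=C/[C@H](C)C[C@]1(C)C[C@H](C)C=[O+]O1.[O-]S(=O)(=O)C(F)(F)F | intermediate
31 | methyl 2-{(3S,4S,6R)-6-[(2R,3E,6S,7E)-2,6-dimethyl-8-phenylocta-3,7-dien-1-yl]-4,6-dimethyl-1,2-dioxan-3-yl}acetate | C[C@H](/C=C/c1ccccc1)C/C=C/[C@H](C)C[C@]1(C)C[C@H](C)[C@H](CC(=O)OC)OO1 | intermediate
32 | lithium salt of 33 | C[C@H](/C=C/c1ccccc1)C/C=C/[C@H](C)C[C@]1(C)C[C@H](C)[C@H](CC(=O)[O-])OO1.[Li+] | intermediate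
33 | 2-{(3S,4S,6R)-6-[(2R,3E,6S,7E)-2,6-dimethyl-8-phenylocta-3,7-dien-1-yl]-4,6-dimethyl-1,2-dioxan-3-yl}acetic acid | C[C@H](/C=C/c1ccccc1)C/C=C/[C@H](C)C[C@]1(C)C[C@H](C)[C@H](CC(=O)O)OO1 | target

**Step count**

Total step count: 19.
Longest linear sequence: 15 steps (steps 1–5, 7–13 and 17–19).

**Steps most likely to fail**

**Step 10.**
What may go wrong:
- Competing 5-exo closure to a 1,2-dioxolane.
- Migration of the β,γ-alkene into conjugation, or epimerisation at C4, during the perhydrolysis.
- Incomplete facial selectivity of the iodonium opening.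

The fallback replaces the iodonium ion by an epoxide whose face is fixed by reagent control. It sets out from 13. Shi epoxidation with the L-sorbose-derived enantiomer of the ketone catalyst (Oxone, K2CO3, buffered MeCN/DMM) should give epoxy alcohol F1. Buffered Dess–Martin oxidation then gives epoxy aldehyde F2, which can no longer conjugate. Urea·H2O2/Sc(OTf)3 in MeOH gives epoxy methoxy hydroperoxide F3. Under the same acid F3 should open the epoxide at tertiary C6 with inversion (6-endo) to give 5-hydroxy-1,2-dioxane F4. Thiocarbonyldiimidazole converts F4 into imidazolylthiocarbonate F5. Barton–McCombie deoxygenation (Bu3SnH, Et3B/air) brings the sequence back to the route at 17.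

**Step 18.**
What may go wrong:
- Erosion of the axial facial selectivity, because the ketene acetal is a very reactive nucleophile.
- Cationic damage of the styrenyl diene, or ionisation of the tertiary C6–O bond, by the Lewis acid.

The fallback moves the C3–C2 bond formation to the alkene-free stage and uses a much less reactive nucleophile. It sets out from 17. Allyltrimethylsilane with catalytic TMSOTf (CH2Cl2, −78 °C) should give 3-allyl-1,2-dioxane F6. Ozonolysis with Me2S work-up gives aldehyde F7. Pinnick oxidation gives acid F8, and TMSCHN2 gives methyl ester F9. Buffered TBAF gives alcohol F10, and Dess–Martin oxidation gives aldehyde F11. Adding F11 to potassiated sulfone 27 (Julia–Kocienski) brings the sequence back to the route at 31.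

**Step 19.**
What may go wrong:
- Base-induced retro-oxa-Michael (E1cB) opening of the β-peroxy ester.
- Base-induced fragmentation at C3–H of the peroxide.

The fallback avoids any basic hydrolysis. It sets out from 28. Trimethylsilyl acetate is converted (LDA, TMSCl, THF, −78 °C) into bis-silyl ketene acetal F12. F12 replaces 29 in the TMSOTf-catalysed substitution and should give trimethylsilyl ester F13. F13 is cleaved by the neutral aqueous work-up, and the sequence comes back to the route at 33.

**Further compounds**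

F1 | step 10 | (2R)-2-{(2S,3S)-3-[(R)-3-(tert-butyldiphenylsilyloxy)-2-methylpropyl]-3-methyloxiran-2-yl}propan-1-ol | CC(C)(C)[Si](c1ccccc1)(c1ccccc1)OC[C@H](C)C[C@]1(C)O[C@H]1[C@H](C)CO
F2 | step 10 | epoxy aldehyde from F1 (configuration as in F1) | CC(C)(C)[Si](c1ccccc1)(c1ccccc1)OC[C@H](C)C[C@]1(C)O[C@H]1[C@H](C)C=O
F3 | step 10 | epoxy methoxy hydroperoxide from F2 (acetal carbon epimers) | CC(C)(C)[Si](c1ccccc1)(c1ccccc1)OC[C@H](C)C[C@]1(C)O[C@H]1[C@H](C)C(OC)OO
F4 | step 10 | (4S,5S,6R)-6-[(R)-3-(tert-butyldiphenylsilyloxy)-2-methylpropyl]-3-methoxy-4,6-dimethyl-1,2-dioxan-5-ol | CC(C)(C)[Si](c1ccccc1)(c1ccccc1)OC[C@H](C)C[C@]1(C)[C@@H](O)[C@H](C)C(OC)OO1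
F5 | step 10 | O-(dioxan-5-yl) 1H-imidazole-1-carbothioate of F4 | CC(C)(C)[Si](c1ccccc1)(c1ccccc1)OC[C@H](C)C[C@]1(C)[C@@H](OC(=S)n2ccnc2)[C@H](C)C(OC)OO1
F6 | step 18 | (3S,4S,6R)-3-allyl-6-[(R)-3-(tert-butyldiphenylsilyloxy)-2-methylpropyl]-4,6-dimethyl-1,2-dioxane | CC(C)(C)[Si](c1ccccc1)(c1ccccc1)OC[C@H](C)C[C@]1(C)C[C@H](C)[C@H](CC=C)OO1
F7 | step 18 | dioxan-3-ylacetaldehyde from F6 (configuration as in F6) | CC(C)(C)[Si](c1ccccc1)(c1ccccc1)OC[C@H](C)C[C@]1(C)C[C@H](C)[C@H](CC=O)OO1
F8 | step 18 | dioxan-3-ylacetic acid from F7 (configuration as in F6) | CC(C)(C)[Si](c1ccccc1)(c1ccccc1)OC[C@H](C)C[C@]1(C)C[C@H](C)[C@H](CC(=O)O)OO1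
F9 | step 18 | methyl dioxan-3-ylacetate from F8 (configuration as in F6) | CC(C)(C)[Si](c1ccccc1)(c1ccccc1)OC[C@H](C)C[C@]1(C)C[C@H](C)[C@H](CC(=O)OC)OO1
F10 | step 18 | primary alcohol from F9 (configuration as in F6) | OC[C@H](C)C[C@]1(C)C[C@H](C)[C@H](CC(=O)OC)OO1
F11 | step 18 | C9 aldehyde from F10 (configuration as in F6) | O=C[C@H](C)C[C@]1(C)C[C@H](C)[C@H](CC(=O)OC)OO1
F12 | step 19 | 1,1-bis(trimethylsilyloxy)ethene | C=C(O[Si](C)(C)C)O[Si](C)(C)C
F13 | step 19 | trimethylsilyl ester of 33 | C[C@H](/C=C/c1ccccc1)C/C=C/[C@H](C)C[C@]1(C)C[C@H](C)[C@H](CC(=O)O[Si](C)(C)C)OO1
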